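**Strategy.** The target is cut back to a cis-fused α-methylene-γ-butyrolactone. The C3 oxygen and the ester carbonyl carbon sit four bonds apart (O–C3–C2–Cα–C=O), so a temporary five-membered lactone ring, absent from the target, can hold the C2 and C3 substituents cis on the dihydrofuran ring. One palladium-mediated operation on an ortho-hydroxyphenyl allenyl carbinol forms O1–C2, Cα–C(=O) and C(=O)–O. It closes the dihydrofuran and lactone rings and sets C2 from the preset C3 carbinol; the allene carbons become C2, Cα and the exocyclic CH2. The precursor is a free phenol carrying the (R)-allenyl carbinol ortho and a silyl-protected (S)-1-hydroxyethyl group para.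

Key step: step 8

Assumption: in step 5 the (R,R)-configured ProPhenol ligand is taken to direct the alkynylzinc to the Re face of the aryl aldehyde; should the sense be opposite, the (S,S)-ligand is used and nothing else changes.

Benzofuran numbering (O1, C2, C3, C5) is used for the bicyclic compounds; Cα is the acrylate α-carbon.

Step 1
Reactants: 1 4'-acetoxyacetophenone (4-acetylphenyl acetate)
Product: 2 4-[(1S)-1-hydroxyethyl]phenyl acetate
Conditions: (R)-2-methyl-CBS-oxazaborolidine [(3aR)-1-methyl-3,3-diphenyltetrahydro-1H,3H-pyrrolo[1,2-c][1,3,2]oxazaborole, 10 mol%], BH3·SMe2, THF, −20 °C; MeOH quench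
Reagents that add atoms: none
Why: Corey–Bakshi–Shibata reduction of an aryl methyl ketone, in which the (R)-oxazaborolidine–borane complex should hold the aryl group away from its B-methyl group and so set the new carbinol as (S), while the aryl acetate is inert to borane at this temperature.

Step 2
Reactants: 2 4-[(1S)-1-hydroxyethyl]phenyl acetate
Product: 4 4-[(1S)-1-(triisopropylsilyloxy)ethyl]phenol, via the silylated aryl acetate 3 (not isolated)
Conditions: TIPSOTf, 2,6-lutidine, CH2Cl2, 0 °C; aqueous work-up; K2CO3 (cat.), MeOH, rt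
Reagents that add atoms: triisopropylsilyl trifluoromethanesulfonate, CC(C)[Si](OS(=O)(=O)C(F)(F)F)(C(C)C)C(C)C
Why: Silyl triflate silylation of the secondary alcohol followed by carbonate-catalysed transesterification of the much more electrophilic aryl acetate leaves the benzylic centre untouched, and a silyl ether is kept here because, unlike an ester, it cannot leave from the para-phenoxide as a quinone methide.

Step 3
Reactants: 4 4-[(1S)-1-(triisopropylsilyloxy)ethyl]phenol; 5 paraformaldehyde
Product: 6 2-hydroxy-5-[(1S)-1-(triisopropylsilyloxy)ethyl]benzaldehyde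
Conditions: anhydrous MgCl2, Et3N, (CH2O)n, THF, reflux; dilute HCl work-up
Reagents that add atoms: paraformaldehyde 5 (as formaldehyde), C=O
Why: Casnati–Skattebøl ortho-formylation, in which the magnesium phenoxide delivers formaldehyde to the ortho position (both ortho sites are equivalent) and a second formaldehyde oxidises the hydroxymethyl intermediate, so that only the salicylaldehyde should form.

Step 4
Reactants: 6 2-hydroxy-5-[(1S)-1-(triisopropylsilyloxy)ethyl]benzaldehyde
Product: 7 2-(triisopropylsilyloxy)-5-[(1S)-1-(triisopropylsilyloxy)ethyl]benzaldehyde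
Conditions: TIPSCl, imidazole, DMF, rt
Reagents that add atoms: triisopropylsilyl chloride, CC(C)[Si](Cl)(C(C)C)C(C)C
Why: Imidazole-promoted silylation of a phenol, with the bulky triisopropylsilyl group chosen because it survives the later carbonate and amine steps, resists migration to the neighbouring alkoxide and is removed at the end by fluoride without acid.

Step 5
Reactants: 7 2-(triisopropylsilyloxy)-5-[(1S)-1-(triisopropylsilyloxy)ethyl]benzaldehyde; 8 ethynyltrimethylsilane
Product: 10 (1R)-1-{2-(triisopropylsilyloxy)-5-[(1S)-1-(triisopropylsilyloxy)ethyl]phenyl}prop-2-yn-1-ol, via the C-trimethylsilyl propargylic alcohol 9 (not isolated)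
Conditions: ZnMe2 (3 equiv), 2,6-bis{[(2R)-2-(hydroxydiphenylmethyl)pyrrolidin-1-yl]methyl}-4-methylphenol [(R,R)-ProPhenol, 10 mol%], Ph3PO (20 mol%), toluene, 0 °C; aqueous NH4Cl work-up; K2CO3 (cat.), MeOH, 0 °C
Reagents that add atoms: ethynyltrimethylsilane 8, C#C[Si](C)(C)C
Why: Catalytic enantioselective alkynylzinc addition to an aryl aldehyde under dinuclear zinc–ProPhenol control should place the alkynyl group on the Re face and set the carbinol of 9 as (S) independently of the remote side-chain centre, and the carbonate-mediated protodesilylation of the C(sp)–Si bond that follows changes the descriptor to (R) by priority only.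

Step 6
Reactants: 10 (1R)-1-{2-(triisopropylsilyloxy)-5-[(1S)-1-(triisopropylsilyloxy)ethyl]phenyl}prop-2-yn-1-ol; 5 paraformaldehyde
Product: 11 (1R)-1-{2-(triisopropylsilyloxy)-5-[(1S)-1-(triisopropylsilyloxy)ethyl]phenyl}buta-2,3-dien-1-ol
Conditions: CuI (0.5 equiv), Cy2NH, (CH2O)n, 1,4-dioxane, reflux
Reagents that add atoms: paraformaldehyde 5 (as formaldehyde), C=O
Why: Crabbé homologation (copper-mediated Mannich reaction of the terminal alkyne, then 1,5-hydride shift with loss of the imine) turns 1-arylprop-2-yn-1-ols into buta-2,3-dien-1-ols without touching the carbinol centre, and the silyl cap keeps the phenol out of the Mannich pathway.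

Step 7
Reactants: 11 (1R)-1-{2-(triisopropylsilyloxy)-5-[(1S)-1-(triisopropylsilyloxy)ethyl]phenyl}buta-2,3-dien-1-ol
Product: 12 2-[(1R)-1-hydroxybuta-2,3-dien-1-yl]-4-[(1S)-1-(triisopropylsilyloxy)ethyl]phenol
Conditions: Bu4NF (1.05 equiv), AcOH (1.05 equiv), THF, 0 °C; crude product used at once
Reagents that add atoms: none
Why: Fluoride cleaves an aryl silyl ether far faster than a hindered secondary alkyl silyl ether because phenoxide is the better leaving group, and the acetic acid buffer keeps the sensitive ortho-hydroxybenzylic allenyl carbinol away from strong base and from acid.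

Step 8
Reactants: 12 2-[(1R)-1-hydroxybuta-2,3-dien-1-yl]-4-[(1S)-1-(triisopropylsilyloxy)ethyl]phenol; 13 carbon monoxide
Product: 14 (3aS,8bS)-3-methylidene-7-[(1S)-1-(triisopropylsilyloxy)ethyl]-3a,8b-dihydro-2H-furo[3,2-b][1]benzofuran-2-one
Conditions: PdCl2(MeCN)2 (10 mol%, divalent palladium), CuCl2 (2.5 equiv), NaOAc (3 equiv), CO (1 atm), MeCN, 0 °C to rt
Reagents that add atoms: carbon monoxide 13, [C-]#[O+]
Why: Proposed new method: divalent palladium should bind the C2=Cα bond of the allene, the phenoxide oxygen adds anti at C2 to leave a vinylpalladium on Cα, CO inserts to an acylpalladium that the C3 hydroxyl captures, and the zerovalent palladium released is reoxidised by CuCl2. The closest known reactions are the PdCl2/CuCl2 cyclisation–alkoxycarbonylation of γ-allenic alcohols to 2-(tetrahydrofuran-2-yl)acrylates and the oxycarbonylative double cyclisation of pent-4-ene-1,3-diols to cis-fused bicyclic lactones, whereas a phenol adding to an allenyl carbinol with lactone closure has not been shown. The dihydrofuran ring closes 5-exo-trig by O1 onto C2, and the lactone ring closes 5-exo-trig by attack of the C3 oxygen on the acyl carbon. The new stereocentre C2 is set by the existing C3 centre, because only the isomer with Cα and the C3 oxygen cis can form the bicyclo[3.3.0] lactone, and coordination of the C3 hydroxyl to palladium should favour that isomer already in the oxypalladation. The step needs the phenol to add 5-exo faster than the C3 hydroxyl adds 5-endo to the allene terminus; the higher acidity of the phenol under acetate buffer should secure this, and the aprotic solvent leaves the C3 hydroxyl as the only trap for the acylpalladium.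

Step 9
Reactants: 14 (3aS,8bS)-3-methylidene-7-[(1S)-1-(triisopropylsilyloxy)ethyl]-3a,8b-dihydro-2H-furo[3,2-b][1]benzofuran-2-one
Product: 17 methyl 2-[(2S,3S)-3-acetoxy-5-[(1S)-1-(triisopropylsilyloxy)ethyl]-2,3-dihydro-1-benzofuran-2-yl]prop-2-enoate, via the lithium hydroxy carboxylate 15 (not isolated), via the hydroxy methyl ester 16 (not isolated)
Conditions: LiOH·H2O (1.05 equiv), THF–H2O, 0 °C; evaporate, toluene azeotrope; MeI, DMF, rt; evaporate volatiles; Ac2O, pyridine, DMAP (cat.), CH2Cl2, 0 °C
Reagents that add atoms: lithium hydroxide, [Li+].[OH-]; iodomethane, CI; acetic anhydride, CC(=O)OC(C)=O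
Why: Saponification of the strained lactone, SN2 methylation of the carboxylate salt and acetylation of the freed secondary alcohol involve no stereocentre, and methylating before acetylating avoids any activated acyl derivative beside the free cis hydroxyl, which would close the lactone again.

Step 10
Reactants: 17 methyl 2-[(2S,3S)-3-acetoxy-5-[(1S)-1-(triisopropylsilyloxy)ethyl]-2,3-dihydro-1-benzofuran-2-yl]prop-2-enoate
Product: 18 methyl 2-[(2S,3S)-3-acetoxy-5-[(1S)-1-hydroxyethyl]-2,3-dihydro-1-benzofuran-2-yl]prop-2-enoate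
Conditions: HF·pyridine, excess pyridine, THF, 0 °C to rt
Reagents that add atoms: none
Why: Fluoride-mediated desilylation under pyridine-buffered, weakly acidic conditions should free the secondary alcohol without the acetate loss or elimination toward the benzofuran that basic fluoride could cause.

Step 11
Reactants: 18 methyl 2-[(2S,3S)-3-acetoxy-5-[(1S)-1-hydroxyethyl]-2,3-dihydro-1-benzofuran-2-yl]prop-2-enoate; 19 angelic acid
Product: 21 (1S)-1-[(2S,3S)-3-acetoxy-2-(3-methoxy-3-oxoprop-1-en-2-yl)-2,3-dihydro-1-benzofuran-5-yl]ethyl (2Z)-2-methylbut-2-enoate, via the angelic 2,4,6-trichlorobenzoic mixed anhydride 20 (not isolated)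
Conditions: 19, 2,4,6-trichlorobenzoyl chloride, Et3N, toluene, rt; then 18, toluene, 70 °C
Reagents that add atoms: angelic acid 19, C/C=C(/C)C(=O)O
Why: Yamaguchi esterification through the preformed mixed anhydride acylates the alcohol with retention at the carbinol and, run without a nucleophilic amine catalyst, is the established way to avoid isomerisation of the angelate to the tiglate.

Compound list
1 | 4'-acetoxyacetophenone | CC(=O)Oc1ccc(cc1)C(C)=O | starting material
2 | 4-[(1S)-1-hydroxyethyl]phenyl acetate | CC(=O)Oc1ccc(cc1)[C@H](C)O | intermediate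
3 | 4-[(1S)-1-(triisopropylsilyloxy)ethyl]phenyl acetate | CC(=O)Oc1ccc(cc1)[C@H](C)O[Si](C(C)C)(C(C)C)C(C)C | intermediate
4 | 4-[(1S)-1-(triisopropylsilyloxy)ethyl]phenol | Oc1ccc(cc1)[C@H](C)O[Si](C(C)C)(C(C)C)C(C)C | intermediate
5 | paraformaldehyde (as formaldehyde) | C=O | starting material
6 | 2-hydroxy-5-[(1S)-1-(triisopropylsilyloxy)ethyl]benzaldehyde | O=Cc1cc(ccc1O)[C@H](C)O[Si](C(C)C)(C(C)C)C(C)C | intermediate
7 | 2-(triisopropylsilyloxy)-5-[(1S)-1-(triisopropylsilyloxy)ethyl]benzaldehyde | O=Cc1cc(ccc1O[Si](C(C)C)(C(C)C)C(C)C)[C@H](C)O[Si](C(C)C)(C(C)C)C(C)C | intermediate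
8 | ethynyltrimethylsilane | C#C[Si](C)(C)C | starting material
9 | (1S)-1-{2-(triisopropylsilyloxy)-5-[(1S)-1-(triisopropylsilyloxy)ethyl]phenyl}-3-(trimethylsilyl)prop-2-yn-1-ol | C[Si](C)(C)C#C[C@@H](O)c1cc(ccc1O[Si](C(C)C)(C(C)C)C(C)C)[C@H](C)O[Si](C(C)C)(C(C)C)C(C)C | intermediate
10 | (1R)-1-{2-(triisopropylsilyloxy)-5-[(1S)-1-(triisopropylsilyloxy)ethyl]phenyl}prop-2-yn-1-ol | C#C[C@@H](O)c1cc(ccc1O[Si](C(C)C)(C(C)C)C(C)C)[C@H](C)O[Si](C(C)C)(C(C)C)C(C)C | intermediate
11 | (1R)-1-{2-(triisopropylsilyloxy)-5-[(1S)-1-(triisopropylsilyloxy)ethyl]phenyl}buta-2,3-dien-1-ol | C=C=C[C@@H](O)c1cc(ccc1O[Si](C(C)C)(C(C)C)C(C)C)[C@H](C)O[Si](C(C)C)(C(C)C)C(C)C | intermediate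
12 | 2-[(1R)-1-hydroxybuta-2,3-dien-1-yl]-4-[(1S)-1-(triisopropylsilyloxy)ethyl]phenol | C=C=C[C@@H](O)c1cc([C@H](C)O[Si](C(C)C)(C(C)C)C(C)C)ccc1O | intermediate
13 | carbon monoxide | [C-]#[O+] | starting material
14 | (3aS,8bS)-3-methylidene-7-[(1S)-1-(triisopropylsilyloxy)ethyl]-3a,8b-dihydro-2H-furo[3,2-b][1]benzofuran-2-one | C=C1C(=O)O[C@H]2c3cc([C@H](C)O[Si](C(C)C)(C(C)C)C(C)C)ccc3O[C@@H]12 | intermediate
15 | lithium 2-[(2S,3S)-3-hydroxy-5-[(1S)-1-(triisopropylsilyloxy)ethyl]-2,3-dihydro-1-benzofuran-2-yl]prop-2-enoate | C=C(C(=O)[O-])[C@@H]1Oc2ccc([C@H](C)O[Si](C(C)C)(C(C)C)C(C)C)cc2[C@@H]1O.[Li+] | intermediate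
16 | methyl 2-[(2S,3S)-3-hydroxy-5-[(1S)-1-(triisopropylsilyloxy)ethyl]-2,3-dihydro-1-benzofuran-2-yl]prop-2-enoate | C=C(C(=O)OC)[C@@H]1Oc2ccc([C@H](C)O[Si](C(C)C)(C(C)C)C(C)C)cc2[C@@H]1O | intermediate
17 | methyl 2-[(2S,3S)-3-acetoxy-5-[(1S)-1-(triisopropylsilyloxy)ethyl]-2,3-dihydro-1-benzofuran-2-yl]prop-2-enoate | C=C(C(=O)OC)[C@@H]1Oc2ccc([C@H](C)O[Si](C(C)C)(C(C)C)C(C)C)cc2[C@@H]1OC(C)=O | intermediate
18 | methyl 2-[(2S,3S)-3-acetoxy-5-[(1S)-1-hydroxyethyl]-2,3-dihydro-1-benzofuran-2-yl]prop-2-enoate | C=C(C(=O)OC)[C@@H]1Oc2ccc([C@H](C)O)cc2[C@@H]1OC(C)=O | intermediate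
19 | angelic acid, (2Z)-2-methylbut-2-enoic acid | C/C=C(/C)C(=O)O | starting material
20 | (2Z)-2-methylbut-2-enoic 2,4,6-trichlorobenzoic anhydride | C/C=C(/C)C(=O)OC(=O)c1c(Cl)cc(Cl)cc1Cl | intermediate
21 | (1S)-1-[(2S,3S)-3-acetoxy-2-(3-methoxy-3-oxoprop-1-en-2-yl)-2,3-dihydro-1-benzofuran-5-yl]ethyl (2Z)-2-methylbut-2-enoate (CNP0168827.1) | C=C(C(=O)OC)[C@@H]1Oc2ccc([C@H](C)OC(=O)/C(C)=C\C)cc2[C@@H]1OC(C)=O | target

Total step count: 11. Longest linear sequence: 11 steps (1 to 21); compounds 5, 8, 13 and 19 are purchased.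

Steps most likely to fail

First, step 8 (proposed new method). The C3 hydroxyl may add to the allene terminus in the 5-endo mode, the benzylic allenyl carbinol may ionise on the Lewis-acidic chlorides, or a trans vinylpalladium that does not revert may drain material. The fallback uses known chemistry, sets out from 12 and returns at 14. Iodoetherification of the allene (I2, NaHCO3, MeCN, 0 °C), the known 5-exo cyclisation of γ-allenols that places iodine on the central allene carbon, should give (2R,3S)-2-(1-iodoethenyl)-5-[(1S)-1-(triisopropylsilyloxy)ethyl]-2,3-dihydro-1-benzofuran-3-ol F1. Palladium-catalysed carbonylative lactonisation of this 3-iodobut-3-en-1-ol unit [Pd(PPh3)4 (zerovalent palladium), CO (1 atm), Et3N, THF, 50 °C], the classical entry to α-methylene-γ-butyrolactones, then closes the lactone of the cis isomer to give 14. Any trans iodide cannot lactonise and is removed there.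

Second, step 5. The bulky ortho-silyloxy group and the electron-rich ring may slow the addition and erode facial selectivity, and C3 epimers would be hard to separate from a remote centre. The fallback sets out from 7 and returns at 9. Addition of lithium (trimethylsilyl)acetylide (from 8 and n-BuLi, THF, −78 °C) gives, as both C1 epimers, 1-{2-(triisopropylsilyloxy)-5-[(1S)-1-(triisopropylsilyloxy)ethyl]phenyl}-3-(trimethylsilyl)prop-2-yn-1-ol F2. MnO2 in CH2Cl2 oxidises it to 1-{2-(triisopropylsilyloxy)-5-[(1S)-1-(triisopropylsilyloxy)ethyl]phenyl}-3-(trimethylsilyl)prop-2-yn-1-one F3. A Midland reduction with B-isopinocampheyl-9-borabicyclo[3.3.1]nonane from (−)-α-pinene [(S)-Alpine-Borane], which tells the slim alkynyl group from the aryl group, should deliver hydride to the Re face and give 9. Compound 9 is then desilylated as in step 5.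

Third, step 9. Hydroxide may add in conjugate fashion to the exocyclic methylene, or the hydroxy carboxylate may close back to the lactone before it is methylated. The fallback sets out from 12 and returns at 17. The iodide F1, made as in the fallback for step 8, is acetylated (Ac2O, pyridine, 0 °C) to (2R,3S)-2-(1-iodoethenyl)-5-[(1S)-1-(triisopropylsilyloxy)ethyl]-2,3-dihydro-1-benzofuran-3-yl acetate F4. Palladium-catalysed methoxycarbonylation of the vinyl iodide [Pd(PPh3)4 (zerovalent palladium), CO (1 atm), MeOH, Et3N, 40 °C] then gives 17 directly, so that no lactone has to be opened. The cis relation then rests on the iodoetherification and on separating F1 from its trans isomer.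

Further compounds
F1 | step 8 | (2R,3S)-2-(1-iodoethenyl)-5-[(1S)-1-(triisopropylsilyloxy)ethyl]-2,3-dihydro-1-benzofuran-3-ol | C=C(I)[C@@H]1Oc2ccc([C@H](C)O[Si](C(C)C)(C(C)C)C(C)C)cc2[C@@H]1O
F2 | step 5 | 1-{2-(triisopropylsilyloxy)-5-[(1S)-1-(triisopropylsilyloxy)ethyl]phenyl}-3-(trimethylsilyl)prop-2-yn-1-ol (both C1 epimers) | C[Si](C)(C)C#CC(O)c1cc(ccc1O[Si](C(C)C)(C(C)C)C(C)C)[C@H](C)O[Si](C(C)C)(C(C)C)C(C)C
F3 | step 5 | 1-{2-(triisopropylsilyloxy)-5-[(1S)-1-(triisopropylsilyloxy)ethyl]phenyl}-3-(trimethylsilyl)prop-2-yn-1-one | C[Si](C)(C)C#CC(=O)c1cc(ccc1O[Si](C(C)C)(C(C)C)C(C)C)[C@H](C)O[Si](C(C)C)(C(C)C)C(C)C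
F4 | step 9 | (2R,3S)-2-(1-iodoethenyl)-5-[(1S)-1-(triisopropylsilyloxy)ethyl]-2,3-dihydro-1-benzofuran-3-yl acetate | C=C(I)[C@@H]1Oc2ccc([C@H](C)O[Si](C(C)C)(C(C)C)C(C)C)cc2[C@@H]1OC(C)=O
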